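**Plan**

1. Retrosynthesis: the two phenolic C–O bonds at ring carbons C2 and C3 are cut first (back to C–H), giving (S)-18-methylicosyl benzoate. Then the C16–C17 bond of the chain is cut, then the ester C–O bond, leading to 16-bromohexadecan-1-ol and benzoyl chloride.
2. Enabling feature: the hydroxyls sit on the neighbouring ring carbons C2 and C3, ortho and meta to the ester-bearing C1, and C4–C6 carry only hydrogen. This is the 2,3-pattern that a toluene-type Rieske dioxygenase puts on a monosubstituted benzene ring.
3. Forward: the benzoate is made first and masks the hydroxyl. The chain is then joined at C16–C17 by copper-catalysed Grignard coupling. The benzene ring, present from the start, is dioxygenated and rearomatised last; no ring is formed.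
4. Stereochemistry: the only stereocentre, C18 (S), is bought in (S)-1-bromo-2-methylbutane, and no step touches it.

Key step: step 3

Assumption: an Escherichia coli strain carrying todC1C2BAD of Pseudomonas putida F1 and alkL is taken as a biocatalyst obtainable by routine cloning and is not counted as a step; the optical purity of the target equals that of purchased 4.

**Route**

Step 1
Reactants: 1 16-bromohexadecan-1-ol; 2 benzoyl chloride
Product: 3 16-bromohexadecyl benzoate
Conditions: Et3N, DMAP (cat.), CH2Cl2, 0 °C → rt
Reagents that add atoms: none
Why: DMAP-catalysed acylation of a primary alcohol by an acid chloride (nucleophilic acyl substitution) is fast at 0 °C, leaves the primary bromide untouched, and installs the benzoate that both masks the hydroxyl during the coupling and is the arene oxidised in the last step.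

Step 2
Reactants: 3 16-bromohexadecyl benzoate; 4 (S)-1-bromo-2-methylbutane
Product: 6 (S)-18-methylicosyl benzoate, via (S)-2-methylbutylmagnesium bromide 5 (not isolated)
Conditions: 4, Mg, THF, 45 °C; then slow addition of 5 (1.3 equiv) to 3, Li2CuCl4 (3 mol%), NMP (4 equiv), THF, 0 → 20 °C; aq. NH4Cl
Reagents that add atoms: none
Why: Copper-catalysed alkyl–alkyl cross-coupling of a primary alkyl Grignard reagent with a primary alkyl bromide (Li2CuCl4) should outrun carbonyl addition when the reagent is added slowly in THF/NMP, so the benzoate should survive, and the stereocentre of 4, β to the carbon–magnesium bond and never a reacting centre, passes unchanged into C18 of 6.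

Step 3
Reactants: 6 (S)-18-methylicosyl benzoate
Product: 8 Gentiside H, via (5S,6R)-cis-dihydrodiol 7 (not isolated)
Conditions: resting cells of E. coli JM109 co-expressing toluene dioxygenase (TodC1C2BA), cis-dihydrodiol dehydrogenase (TodD) and AlkL; 6 as methyl-β-cyclodextrin complex, KH2PO4/K2HPO4 buffer pH 7.0, glucose, air, 30 °C; EtOAc extraction
Reagents that add atoms: dioxygen, O=O
Why: Proposed new method: the reduced divalent iron centre of the oxygenase, fed with two electrons from NADH through the reductase, the ferredoxin and the Rieske [2Fe-2S] cluster, binds O2 and adds both oxygen atoms to one face of the C2–C3 bond of the benzoate ring to give cis-dihydrodiol 7; the NAD-dependent dehydrogenase then oxidises one carbinol of 7 to a hydroxy dienone that tautomerises to the catechol and returns the NADH, so the cascade is in sum arene plus O2. The closest known reaction type is the whole-cell toluene dioxygenase cis-dihydroxylation of methyl and other short-chain alkyl benzoates at the 2,3-positions, together with dehydrogenase aromatisation of arene cis-dihydrodiols to 3-substituted catechols; the new element is the C21 ester residue. No ring is closed. The two carbinol stereocentres of 7 are set by the enzyme pocket (5S,6R expected by analogy with the short esters) and vanish on aromatisation, while C18 of the chain is remote and untouched. The step needs 2,3-attack over ipso-1,2 or 3,4-attack and no oxidation of the chain: the neutral ester, unlike a carboxylate, should be held like the methyl group of toluene so that the ortho and meta carbons lie over the iron, the chain offers no benzylic or otherwise activated C–H, and the long alkyl group is expected to trail out through the substrate channel. Uptake of the very lipophilic ester is addressed by feeding it as a cyclodextrin inclusion complex to cells that also carry the outer-membrane channel AlkL, and the E. coli host has no catechol ring-cleavage enzymes.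

**Compound list**

1 | 16-bromohexadecan-1-ol | OCCCCCCCCCCCCCCCCBr | starting material
2 | benzoyl chloride | O=C(Cl)c1ccccc1 | starting material
3 | 16-bromohexadecyl benzoate | BrCCCCCCCCCCCCCCCCOC(=O)c1ccccc1 | intermediate
4 | (S)-1-bromo-2-methylbutane | CC[C@H](C)CBr | starting material
5 | (S)-2-methylbutylmagnesium bromide | CC[C@H](C)C[Mg]Br | intermediate
6 | (S)-18-methylicosyl benzoate | CC[C@H](C)CCCCCCCCCCCCCCCCCOC(=O)c1ccccc1 | intermediate
7 | (S)-18-methylicosyl (5S,6R)-5,6-dihydroxycyclohexa-1,3-diene-1-carboxylate | CC[C@H](C)CCCCCCCCCCCCCCCCCOC(=O)C1=CC=C[C@@H]([C@@H]1O)O | intermediate
8 | Gentiside H, (S)-18-methylicosyl 2,3-dihydroxybenzoate | CC[C@H](C)CCCCCCCCCCCCCCCCCOC(=O)c1cccc(O)c1O | target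

Total step count: 3
Longest linear sequence: 3 steps (1 → 3 → 6 → 8)

**Steps most likely to fail**

Step 3. The ester may fail to cross the cell envelope or to thread its chain into the active-site channel, giving no turnover or only uncoupled reduction of O2. Hydrolysis of the ester by host esterases and autoxidation of the catechol in aerated buffer could add to the loss. The fallback uses known chemistry, sets out from 6 and comes back at 8. The benzoate is saponified (KOH, MeOH/THF, 60 °C) to (S)-18-methylicosan-1-ol F1. This is esterified with commercial 2,3-bis(benzyloxy)benzoic acid (DCC, DMAP cat., CH2Cl2, rt; Steglich esterification) to (S)-18-methylicosyl 2,3-bis(benzyloxy)benzoate F2. Hydrogenolysis of the two benzyl ethers (H2, Pd/C, EtOAc, rt) then gives 8, the alkyl benzoate ester being inert to these conditions. Here the catechol oxygens arrive with the acid instead of by C–H oxidation.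

Step 2. The Grignard reagent may add to the benzoate carbonyl faster than it couples, and reduction or elimination at the bromide and homocoupling may also intrude. The fallback sets out from 3 and 4 and comes back at 6. Zinc insertion into 4 (Zn dust, I2 cat., N,N-dimethylacetamide, 80 °C) gives (S)-2-methylbutylzinc bromide F3, a reagent that does not attack esters. It is joined to 3 by a palladium-catalysed alkyl–alkyl Negishi coupling (Pd2(dba)3, tricyclopentylphosphine, N-methylimidazole, THF/NMP, 80 °C). The stereocentre is again β to the metal and is not at risk.

Step 1. The ammonium chloride formed may partly exchange the terminal bromide for chloride, or the amine bases may slowly be quaternised by the primary bromide; either would spoil the coupling partner. The fallback sets out from 1 and comes back at 3. It is a Fischer esterification of 1 with benzoic acid (TsOH cat., toluene, reflux, Dean–Stark trap), which needs neither amine nor chloride. This path passes through no new compound (F0).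

**Further compounds**

F1 | step 3 | (S)-18-methylicosan-1-ol | CC[C@H](C)CCCCCCCCCCCCCCCCCO
F2 | step 3 | (S)-18-methylicosyl 2,3-bis(benzyloxy)benzoate | CC[C@H](C)CCCCCCCCCCCCCCCCCOC(=O)c1cccc(OCc2ccccc2)c1OCc1ccccc1
F3 | step 2 | (S)-2-methylbutylzinc bromide | CC[C@H](C)C[Zn]Br
F0 | step 1 | none | none
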